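**Plan**

1. Numbering used throughout: C1 lactone C=O, C2, C3 (enol), C4 and C6 (CHMe), C5, C7 (ketone), C8, C9, C10, C11 (CHOH), C12 (C(Me)–O), C13 (CHMe), C14, C15 (C–O–C1), C16 (bonded to C2, C8, C15 and the ether oxygen that bridges to C12).
2. Retrosynthesis: cut C8–C16 (transannular Michael addition after conjugate reduction), C8=C9 (ring-closing metathesis), C2–C3 (acylation of the C2-lithiated tetronate by a δ-lactone), then C11–C12 (key step), O–C12 (alkyne hydroalkoxylation), C2–C16 (Dieckmann), C15–OH and C14–C15 (on a butyrolactone).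
3. Forward ring order: γ-butyrolactone template → spiro-tetronate → oxane ring O–C12–C13–C14–C15–C16 with exocyclic C12=CH2 → cyclohexane C10–C15 and with it the 2-oxabicyclo[2.2.2]octane → 11-membered enone → cyclopentane and cyclooctane together.
4. Feature that makes the key event possible: C12 is a fully substituted carbon carrying a methyl group and the ring ether oxygen, next to the secondary carbinol C11. It is therefore the Markovnikov hydrogen-atom adduct of the enol ether C12=CH2 of the oxane ring, joined to an aldehyde carbon that hangs from C15 across that ring.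
5. Stereochemistry: C10 by ligand-controlled rhodium conjugate addition, C13 from methyl (S)-3-hydroxy-2-methylpropanoate, C15 by enolate hydroxylation anti to the C10 substituent, C11 and C12 in the key step, C4 and C6 from desymmetrised meso-2,4-dimethylglutaric anhydride, C8 and C16 by the transannular closure.

Key step: step 14

Remark (assumption): the sense of induction of (R)-BINAP in step 1 and of (DHQD)2AQN in step 18 is taken from the usual models for these catalysts; the mirror-image ligand or the pseudo-enantiomeric alkaloid is used if the sense proves opposite.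
Remark: metal enolates, organolithium compounds and radicals that are formed and consumed within one reagent sequence are described in the Why lines and carry no number.
Remark: compounds 25, 26 and 27 are mixtures of the two C7 epimers; C7 becomes a ketone in step 22.

**Route**

Step 1
Reactants: 1 furan-2(5H)-one
Product: 2 (R)-4-[(E)-2-phenylethenyl]dihydrofuran-2(3H)-one
Conditions: (E)-2-phenylethenylboronic acid (2 equiv), Rh(acac)(C2H4)2 (3 mol %), (R)-BINAP (3.3 mol %), dioxane/H2O 10:1, 100 °C
Reagents that add atoms: (E)-2-phenylethenylboronic acid OB(O)/C=C/c1ccccc1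
Why: Hayashi–Miyaura asymmetric 1,4-addition, in which the alkenylrhodium species bound to the chiral bisphosphine adds to one enantioface of the butenolide and so sets C10, the styryl group being a masked formyl group (C11).

Step 2
Reactants: 2 (R)-4-[(E)-2-phenylethenyl]dihydrofuran-2(3H)-one
Product: 4 (S)-4-(dimethoxymethyl)dihydrofuran-2(3H)-one, via (S)-5-oxotetrahydrofuran-3-carbaldehyde 3 (not isolated)
Conditions: O3, CH2Cl2/MeOH, −78 °C; Me2S; then HC(OMe)3, TsOH·H2O (cat.), MeOH, 23 °C
Reagents that add atoms: trimethyl orthoformate COC(OC)OC; ozone [O-][O+]=O (oxygen atom of intermediate 3)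
Why: Ozonolysis with reductive work-up cleaves the styryl group to the C11 aldehyde, which is acetalised at once in the same flask so that C10 does not epimerise and the aldehyde survives the enolate chemistry that follows.

Step 3
Reactants: 5 methyl (S)-3-hydroxy-2-methylpropanoate
Product: 6 methyl (S)-3-[(tert-butyldimethylsilyl)oxy]-2-methylpropanoate
Conditions: t-BuMe2SiCl, imidazole, CH2Cl2, 23 °C
Reagents that add atoms: tert-butyldimethylsilyl chloride CC(C)(C)[Si](C)(C)Cl
Why: Standard silylation of the primary alcohol protects it through the reduction and the homologation.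

Step 4
Reactants: 6 methyl (S)-3-[(tert-butyldimethylsilyl)oxy]-2-methylpropanoate
Product: 7 (S)-3-[(tert-butyldimethylsilyl)oxy]-2-methylpropanal
Conditions: i-Bu2AlH (1.05 equiv), CH2Cl2, −78 °C; aq. potassium sodium tartrate
Reagents that add atoms: none
Why: At −78 °C the aluminium hemiacetal formed by one hydride transfer is stable until work-up, so the ester is reduced only to the aldehyde, which is used at once to keep the α-stereocentre.

Step 5
Reactants: 7 (S)-3-[(tert-butyldimethylsilyl)oxy]-2-methylpropanal
Product: 8 (R)-tert-butyldimethyl[(2-methylbut-3-yn-1-yl)oxy]silane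
Conditions: dimethyl (1-diazo-2-oxopropyl)phosphonate, K2CO3, MeOH, 0 → 23 °C
Reagents that add atoms: dimethyl (1-diazo-2-oxopropyl)phosphonate CC(=O)C(=[N+]=[N-])P(=O)(OC)OC
Why: Ohira–Bestmann (Seyferth–Gilbert) homologation converts the aldehyde into the terminal alkyne under mild conditions that leave the adjacent stereocentre (the future C13) intact.

Step 6
Reactants: 8 (R)-tert-butyldimethyl[(2-methylbut-3-yn-1-yl)oxy]silane
Product: 9 (R)-2-methylbut-3-yn-1-ol
Conditions: Bu4NF, THF, 0 °C
Reagents that add atoms: none
Why: Fluoride cleaves the silyl ether to free the primary alcohol, which is kept in solution because it is volatile.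

Step 7
Reactants: 9 (R)-2-methylbut-3-yn-1-ol
Product: 10 (R)-2-methylbut-3-yn-1-yl trifluoromethanesulfonate
Conditions: Tf2O, 2,6-lutidine, CH2Cl2, −78 °C; used at once
Reagents that add atoms: trifluoromethanesulfonic anhydride O=S(=O)(OS(=O)(=O)C(F)(F)F)C(F)(F)F
Why: Triflation makes the β-branched primary carbon reactive enough for SN2 alkylation of a lactone enolate at low temperature.

Step 8
Reactants: 4 (S)-4-(dimethoxymethyl)dihydrofuran-2(3H)-one; 10 (R)-2-methylbut-3-yn-1-yl trifluoromethanesulfonate
Product: 11 (3S,4S)-4-(dimethoxymethyl)-3-[(2S)-2-methylbut-3-yn-1-yl]dihydrofuran-2(3H)-one (trans)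
Conditions: LiN(i-Pr)2 (1.05 equiv), THF, −78 °C; then 10 (1.2 equiv), −78 → −30 °C
Reagents that add atoms: none
Why: SN2 alkylation of the lithium lactone enolate by the primary triflate forms C14–C15, the electrophile entering anti to the C10 substituent; the configuration at C15 is reset in step 9.

Step 9
Reactants: 11 (3S,4S)-4-(dimethoxymethyl)-3-[(2S)-2-methylbut-3-yn-1-yl]dihydrofuran-2(3H)-one
Product: 12 (3S,4R)-4-(dimethoxymethyl)-3-hydroxy-3-[(2S)-2-methylbut-3-yn-1-yl]dihydrofuran-2(3H)-one (hydroxyl trans to the dimethoxymethyl group)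
Conditions: KN(SiMe3)2 (2.2 equiv), THF, −78 °C; then trans-2-(phenylsulfonyl)-3-phenyloxaziridine (1.3 equiv); aq. NH4Cl
Reagents that add atoms: trans-2-(phenylsulfonyl)-3-phenyloxaziridine O=S(=O)(c1ccccc1)N1OC1c1ccccc1
Why: Enolate hydroxylation by the N-sulfonyloxaziridine delivers oxygen to the face of the lactone enolate anti to the C10 dimethoxymethyl group, which sets the C15 carbinol with the hydroxyl trans to C11 and the alkynyl arm cis to it (the second equivalent of base covers the alkyne C–H).

Step 10
Reactants: 12 (3S,4R)-4-(dimethoxymethyl)-3-hydroxy-3-[(2S)-2-methylbut-3-yn-1-yl]dihydrofuran-2(3H)-one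
Product: 13 (3S,4R)-4-(dimethoxymethyl)-3-[(2S)-2-methylbut-3-yn-1-yl]-2-oxotetrahydrofuran-3-yl acetate
Conditions: Ac2O, 4-(dimethylamino)pyridine, Et3N, CH2Cl2, 40 °C
Reagents that add atoms: acetic anhydride CC(=O)OC(C)=O
Why: Nucleophilic catalysis by 4-(dimethylamino)pyridine acetylates the hindered tertiary alcohol and installs C1 and C2 of the tetronate.

Step 11
Reactants: 13 (3S,4R)-4-(dimethoxymethyl)-3-[(2S)-2-methylbut-3-yn-1-yl]-2-oxotetrahydrofuran-3-yl acetate
Product: 14 (5S)-4-hydroxy-5-[(2R)-1-hydroxy-3,3-dimethoxypropan-2-yl]-5-[(2S)-2-methylbut-3-yn-1-yl]furan-2(5H)-one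
Conditions: LiN(SiMe3)2 (3.5 equiv), THF, −78 → 0 °C; aq. NH4Cl, then citric acid to pH 4 at 0 °C
Reagents that add atoms: none
Why: Dieckmann condensation, in which the acetate enolate attacks the lactone carbonyl C16 (5-exo-trig), the tetrahedral intermediate expels the C9 alkoxide and the tetronic acid results with C15 untouched, the acetal surviving the pH 4 work-up.

Step 12
Reactants: 14 (5S)-4-hydroxy-5-[(2R)-1-hydroxy-3,3-dimethoxypropan-2-yl]-5-[(2S)-2-methylbut-3-yn-1-yl]furan-2(5H)-one
Product: 15 (6S,7aS)-7a-[(2R)-1-hydroxy-3,3-dimethoxypropan-2-yl]-6-methyl-5-methylidene-5,6,7,7a-tetrahydro-2H-furo[3,2-b]pyran-2-one (C13 methyl trans to the C15 side chain)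
Conditions: AuCl (5 mol %), K2CO3 (10 mol %), MeCN, 23 °C
Reagents that add atoms: none
Why: Cycloisomerisation of the kind known for alkynoic acids, in which AuCl activates the terminal alkyne and the tetronate oxygen adds 6-exo-dig in the Markovnikov sense, forming the O–C12 bond and the oxane ring with its exocyclic enol ether while C13 and C15 are untouched.

Step 13
Reactants: 15 (6S,7aS)-7a-[(2R)-1-hydroxy-3,3-dimethoxypropan-2-yl]-6-methyl-5-methylidene-5,6,7,7a-tetrahydro-2H-furo[3,2-b]pyran-2-one
Product: 16 (2R)-3-hydroxy-2-[(6S,7aS)-6-methyl-5-methylidene-2-oxo-5,6,7,7a-tetrahydro-2H-furo[3,2-b]pyran-7a-yl]propanal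
Conditions: pyridinium p-toluenesulfonate (10 mol %), acetone/H2O 10:1, 40 °C
Reagents that add atoms: water O
Why: Acid-catalysed acetal hydrolysis unmasks the C11 aldehyde only after the tetronate oxygen is blocked (a free tetronic acid would condense with it), and the enol ether should survive because it is a vinylogous enol ester that is protonated far more slowly than an alkyl enol ether.

Step 14
Reactants: 16 (2R)-3-hydroxy-2-[(6S,7aS)-6-methyl-5-methylidene-2-oxo-5,6,7,7a-tetrahydro-2H-furo[3,2-b]pyran-7a-yl]propanal
Product: 17 oxabicyclic diol: spiro-tetronate whose enol oxygen bridges to C12 in a 2-oxabicyclo[2.2.2]octane, with CH2OH on C10 and OH on C11 (anti to the ring oxygen on C12), configuration at C10, C11, C12, C13 and C15 as in the target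
Conditions: Fe(acac)3 (1.0 equiv), PhSiH3 (2.5 equiv, added over 1 h), EtOH/ethylene glycol 5:1 (0.02 M), 60 °C, argon
Reagents that add atoms: none
Why: Proposed new method: an iron hydride formed from Fe(acac)3 and PhSiH3 transfers a hydrogen atom to the terminal carbon of the C12 enol ether (Markovnikov), which makes the C12 methyl group and the tertiary α-oxy radical at C12; this nucleophilic radical adds to the aldehyde carbon C11, and the alkoxy radical is reduced by divalent iron and protonated by ethanol, the closest known reaction types being the Fe(acac)3/PhSiH3 hydrogen-atom-transfer cyclisation of alkenes onto ketones and the hydrogen-atom-transfer Giese coupling of enol ethers. The new bond closes the cyclohexane C10–C11–C12–C13–C14–C15 and at the same time the second oxane O–C12–C11–C10–C15–C16, both by 6-exo-trig attack on the C=O carbon, so that the 2-oxabicyclo[2.2.2]octane is complete. C12 is fixed by the bridge, because the radical can only be reached on the face of the oxane ring that carries the C15 side chain. C11 is set by the aldehyde rotamer in which the carbonyl oxygen points away from the ring oxygen on C12 and eclipses C10–H rather than the C9 hydroxymethyl group, which places the new hydroxyl anti to the ether oxygen as in the target. The step needs hydrogen-atom transfer to the 1,1-disubstituted enol ether only (it is the sole electron-rich terminal alkene, the tetronate C2=C16 being trisubstituted and electron-poor) and reduction of the alkoxy radical faster than a second hydrogen-atom transfer to the C12 radical; addition to C=O is reversible, but ring opening only returns the same C12 radical, so slow addition of the silane and high dilution should favour the bicycle.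

Step 15
Reactants: 17 oxabicyclic diol
Product: 18 bis(triethylsilyl) ether of 17 (C9–OSiEt3 and C11–OSiEt3)
Conditions: Et3SiOTf (2.5 equiv), 2,6-lutidine, CH2Cl2, −78 → 0 °C
Reagents that add atoms: triethylsilyl trifluoromethanesulfonate CC[Si](CC)(CC)OS(=O)(=O)C(F)(F)F
Why: Silylation of both hydroxyl groups protects C11–OH for the organolithium step and turns C9–OH into the group that step 16 oxidises.

Step 16
Reactants: 18 bis(triethylsilyl) ether
Product: 19 C9 aldehyde (formyl group on C10, C11–OSiEt3 retained)
Conditions: (COCl)2, DMSO, CH2Cl2, −78 → −30 °C; then Et3N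
Reagents that add atoms: none
Why: Under Swern conditions the chlorosulfonium salt attacks the unhindered primary silyl ether oxygen, the silyl group leaves as Et3SiCl and the alkoxysulfonium ylide collapses to the aldehyde, while the hindered secondary silyl ether at C11 is inert.

Step 17
Reactants: 19 C9 aldehyde
Product: 20 C10-vinyl core (vinyl group on C10, C11–OSiEt3, tetronate C2–H)
Conditions: Ph3PCH3Br, KN(SiMe3)2, THF, 0 °C; then 19, −78 → 0 °C
Reagents that add atoms: methyltriphenylphosphonium bromide C[P+](c1ccccc1)(c1ccccc1)c1ccccc1.[Br-]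
Why: Wittig methylenation at low temperature converts the C9 aldehyde into the vinyl group without epimerising C10.

Step 18
Reactants: 21 cis-3,5-dimethyloxane-2,6-dione (meso-2,4-dimethylglutaric anhydride)
Product: 22 (2R,4S)-5-methoxy-2,4-dimethyl-5-oxopentanoic acid
Conditions: MeOH (10 equiv), (DHQD)2AQN (10 mol %), Et2O, −20 °C
Reagents that add atoms: methanol CO
Why: The bis-cinchona alkaloid acts as a chiral general base and directs methanol to one of the two enantiotopic carbonyl groups of the meso anhydride, which sets C4 and C6 at once.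

Step 19
Reactants: 22 (2R,4S)-5-methoxy-2,4-dimethyl-5-oxopentanoic acid
Product: 24 methyl (2S,4R)-2,4-dimethyl-5-oxopentanoate, via acid chloride 23 (not isolated)
Conditions: (COCl)2, DMF (cat.), CH2Cl2, 0 → 23 °C; concentrate; then LiAlH(O-t-Bu)3 (1.05 equiv), THF, −78 °C
Reagents that add atoms: oxalyl chloride ClC(=O)C(Cl)=O (chlorine atom of intermediate 23)
Why: The acid is activated as its chloride and reduced by the hindered, mild hydride LiAlH(O-t-Bu)3, which stops at the aldehyde and does not touch the methyl ester.

Step 20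
Reactants: 24 methyl (2S,4R)-2,4-dimethyl-5-oxopentanoate
Product: 26 (3S,5R)-6-ethenyl-3,5-dimethyloxan-2-one (both C6 epimers), via hydroxy ester 25 (not isolated)
Conditions: CH2=CHMgBr (1.1 equiv), THF, −78 → 23 °C; aq. NH4Cl
Reagents that add atoms: vinylmagnesium bromide C=C[Mg]Br
Why: The Grignard reagent adds to the aldehyde in preference to the ester and the alkoxide lactonises on warming, which gives the C3 acyl donor with the C7 carbinol and the C8 vinyl carbon in place.

Step 21
Reactants: 20 C10-vinyl core; 26 (3S,5R)-6-ethenyl-3,5-dimethyloxan-2-one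
Product: 27 C3 ketone with C7 carbinol (3-acyl tetronate carrying the chain C3(=O)–C4H(Me)–C5H2–C6H(Me)–C7H(OH)–CH=CH2; both C7 epimers)
Conditions: 20, t-BuLi (1.1 equiv), THF, −78 °C; then 26 (1.3 equiv), −78 → −40 °C; aq. NH4Cl
Reagents that add atoms: none
Why: Deprotonation of the tetronate at C2 gives a vinyllithium that attacks the δ-lactone carbonyl, and because the tetrahedral lithium hemiketal survives until work-up the C3 ketone and the C2–C3 bond are obtained in one operation without a second addition.

Step 22
Reactants: 27 C3 ketone with C7 carbinol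
Product: 28 dienone (C7 vinyl ketone, C10 vinyl group)
Conditions: Dess–Martin periodinane, NaHCO3, CH2Cl2, 0 → 23 °C
Reagents that add atoms: none
Why: Dess–Martin oxidation of the allylic C7 alcohol gives the vinyl ketone under buffered conditions that leave the silyl ether and the C4 and C6 stereocentres untouched.

Step 23
Reactants: 28 dienone
Product: 29 macrocyclic E-enone silyl ether (11-membered ring C2–C3–C4–C5–C6–C7–C8=C9–C10–C15–C16)
Conditions: second-generation Grubbs catalyst RuCl2(=CHPh)(H2IMes)(PCy3) (10 mol %), CH2Cl2 (1 mM), 40 °C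
Reagents that add atoms: none
Why: Ring-closing metathesis between the C10 vinyl group and the vinyl ketone releases ethene and closes the 11-membered ring as the conjugated E-enone, a closure with close precedent on 3-acyl spirotetronates of this type.

Step 24
Reactants: 29 macrocyclic E-enone silyl ether
Product: 30 macrocyclic E-enone with free C11–OH
Conditions: HF·pyridine, pyridine/THF, 0 → 23 °C
Reagents that add atoms: none
Why: Buffered fluoride removes the C11 silyl ether without touching the enone.

Step 25
Reactants: 30 macrocyclic E-enone with free C11–OH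
Product: 31 abyssomicin N
Conditions: LiBH(s-Bu)3 (2.2 equiv), THF, −78 → −20 °C; aq. NH4Cl
Reagents that add atoms: none
Why: Conjugate hydride addition to the strained enone gives the C7–C8 enolate, which adds across the ring to C16 of the 3-acyl tetronate (transannular Michael addition, 5-exo-trig for the cyclopentane, closing the cyclooctane at the same time), the cage allowing only one face at C16 and C8, and protonation of the β-keto lactone enolate gives the hydrogen-bonded enol; macrocyclic enones of this class are known to give the cage in this way.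

**Compound list**

1 | furan-2(5H)-one | O=C1C=CCO1 | starting material
2 | (R)-4-[(E)-2-phenylethenyl]dihydrofuran-2(3H)-one | O=C1C[C@@H](CO1)/C=C/c1ccccc1 | intermediate
3 | (S)-5-oxotetrahydrofuran-3-carbaldehyde | O=C1C[C@@H](CO1)C=O | intermediate
4 | (S)-4-(dimethoxymethyl)dihydrofuran-2(3H)-one | O=C1C[C@@H](CO1)C(OC)OC | intermediate
5 | methyl (S)-3-hydroxy-2-methylpropanoate | COC(=O)[C@@H](C)CO | starting material
6 | methyl (S)-3-[(tert-butyldimethylsilyl)oxy]-2-methylpropanoate | COC(=O)[C@@H](C)CO[Si](C)(C)C(C)(C)C | intermediate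
7 | (S)-3-[(tert-butyldimethylsilyl)oxy]-2-methylpropanal | O=C[C@@H](C)CO[Si](C)(C)C(C)(C)C | intermediate
8 | (R)-tert-butyldimethyl[(2-methylbut-3-yn-1-yl)oxy]silane | C#C[C@@H](C)CO[Si](C)(C)C(C)(C)C | intermediate
9 | (R)-2-methylbut-3-yn-1-ol | C#C[C@@H](C)CO | intermediate
10 | (R)-2-methylbut-3-yn-1-yl trifluoromethanesulfonate | C#C[C@@H](C)COS(=O)(=O)C(F)(F)F | intermediate
11 | (3S,4S)-4-(dimethoxymethyl)-3-[(2S)-2-methylbut-3-yn-1-yl]dihydrofuran-2(3H)-one | C#C[C@@H](C)C[C@@H]1C(=O)OC[C@H]1C(OC)OC | intermediate
12 | (3S,4R)-4-(dimethoxymethyl)-3-hydroxy-3-[(2S)-2-methylbut-3-yn-1-yl]dihydrofuran-2(3H)-one | O[C@]1(C[C@H](C)C#C)C(=O)OC[C@H]1C(OC)OC | intermediate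
13 | (3S,4R)-4-(dimethoxymethyl)-3-[(2S)-2-methylbut-3-yn-1-yl]-2-oxotetrahydrofuran-3-yl acetate | CC(=O)O[C@]1(C[C@H](C)C#C)C(=O)OC[C@H]1C(OC)OC | intermediate
14 | (5S)-4-hydroxy-5-[(2R)-1-hydroxy-3,3-dimethoxypropan-2-yl]-5-[(2S)-2-methylbut-3-yn-1-yl]furan-2(5H)-one | O=C1C=C(O)[C@](O1)(C[C@H](C)C#C)[C@@H](CO)C(OC)OC | intermediate
15 | (6S,7aS)-7a-[(2R)-1-hydroxy-3,3-dimethoxypropan-2-yl]-6-methyl-5-methylidene-5,6,7,7a-tetrahydro-2H-furo[3,2-b]pyran-2-one | O=C1C=C2OC(=C)[C@@H](C)C[C@]2(O1)[C@@H](CO)C(OC)OC | intermediate
16 | (2R)-3-hydroxy-2-[(6S,7aS)-6-methyl-5-methylidene-2-oxo-5,6,7,7a-tetrahydro-2H-furo[3,2-b]pyran-7a-yl]propanal | O=C1C=C2OC(=C)[C@@H](C)C[C@]2(O1)[C@@H](CO)C=O | intermediate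
17 | oxabicyclic diol (spiro-tetronate fused through its enol oxygen to the 2-oxabicyclo[2.2.2]octane; CH2OH on C10, OH on C11 anti to the ring oxygen; C12 and C13 methyl groups) | O=C1C=C2O[C@@]3(C)[C@@H](C)C[C@]2(O1)[C@@H](CO)[C@@H]3O | intermediate
18 | bis(triethylsilyl) ether of 17 | O=C1C=C2O[C@@]3(C)[C@@H](C)C[C@]2(O1)[C@@H](CO[Si](CC)(CC)CC)[C@@H]3O[Si](CC)(CC)CC | intermediate
19 | C9 aldehyde (C10–CHO, C11–OSiEt3) | O=C1C=C2O[C@@]3(C)[C@@H](C)C[C@]2(O1)[C@@H](C=O)[C@@H]3O[Si](CC)(CC)CC | intermediate
20 | C10-vinyl core (C10–CH=CH2, C11–OSiEt3) | O=C1C=C2O[C@@]3(C)[C@@H](C)C[C@]2(O1)[C@@H](C=C)[C@@H]3O[Si](CC)(CC)CC | intermediate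
21 | cis-3,5-dimethyloxane-2,6-dione (meso-2,4-dimethylglutaric anhydride) | O=C1OC(=O)[C@@H](C)C[C@H]1C | starting material
22 | (2R,4S)-5-methoxy-2,4-dimethyl-5-oxopentanoic acid | OC(=O)[C@H](C)C[C@H](C)C(=O)OC | intermediate
23 | methyl (2S,4R)-5-chloro-2,4-dimethyl-5-oxopentanoate | ClC(=O)[C@H](C)C[C@H](C)C(=O)OC | intermediate
24 | methyl (2S,4R)-2,4-dimethyl-5-oxopentanoate | O=C[C@H](C)C[C@H](C)C(=O)OC | intermediate
25 | methyl (2S,4R)-5-hydroxy-2,4-dimethylhept-6-enoate (both C5 epimers) | C=CC(O)[C@H](C)C[C@H](C)C(=O)OC | intermediate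
26 | (3S,5R)-6-ethenyl-3,5-dimethyloxan-2-one (both C6 epimers) | C=CC1OC(=O)[C@@H](C)C[C@H]1C | intermediate
27 | C3 ketone with C7 carbinol (both C7 epimers; C10 vinyl, C11–OSiEt3) | C=CC(O)[C@H](C)C[C@H](C)C(=O)C1=C2O[C@@]3(C)[C@@H](C)C[C@]2(OC1=O)[C@@H](C=C)[C@@H]3O[Si](CC)(CC)CC | intermediate
28 | dienone (C7 vinyl ketone, C10 vinyl, C11–OSiEt3) | C=CC(=O)[C@H](C)C[C@H](C)C(=O)C1=C2O[C@@]3(C)[C@@H](C)C[C@]2(OC1=O)[C@@H](C=C)[C@@H]3O[Si](CC)(CC)CC | intermediate
29 | macrocyclic E-enone silyl ether | C[C@@H]1C[C@H](C)C(=O)C2=C3O[C@@]4(C)[C@@H](C)C[C@]3(OC2=O)[C@@H](/C=C/C1=O)[C@@H]4O[Si](CC)(CC)CC | intermediate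
30 | macrocyclic E-enone with free C11–OH | C[C@@H]1C[C@H](C)C(=O)C2=C3O[C@@]4(C)[C@@H](C)C[C@]3(OC2=O)[C@@H](/C=C/C1=O)[C@@H]4O | intermediate
31 | abyssomicin N | C[C@@H]1C[C@H](C)/C(O)=C2/C(=O)O[C@]34C[C@H](C)[C@]5(C)O[C@]23[C@@H](C[C@H]4[C@@H]5O)C1=O | target

**Count**

Total step count: 25.
Longest linear sequence: 20 steps (steps 3–17, then 21–25, from methyl (S)-3-hydroxy-2-methylpropanoate).

**Steps most likely to fail**

Step 14 (labelled step). The C12 radical may take up a second hydrogen atom before it closes, the alkoxy radical may fragment back faster than it is reduced, or the aldehyde may be attacked on the wrong face. The fallback uses known reactions, sets out from 13 and comes back at 17. Hydrolysis of the acetal of 13 (pyridinium p-toluenesulfonate, wet acetone) gives the acetoxy-lactone ynal F1. Nickel-catalysed reductive cyclisation of the ynal (Ni(cod)2, PBu3, Et3SiH, THF) forms the C11–C12 bond from the alkyne side and gives the lactone-fused 2-methylidenecyclohexyl triethylsilyl ether F2, the silyloxy group being expected trans to the lactone CH2 on C10. LiN(SiMe3)2 in THF then brings about the Dieckmann condensation to the spiro-tetronic acid F3. Camphorsulfonic acid in CH2Cl2 adds the tetronic acid O–H across the exocyclic alkene in the Markovnikov sense (C12 cation, O–C12 bond, C12 methyl group), and aqueous work-up removes the silyl group to give 17.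

Step 12. The ambident tetronate may attack the activated alkyne through C2 (carbocyclisation), or the exocyclic double bond may move into the ring under the Lewis acidic catalyst. The fallback sets out from 14 and comes back at 15. Iodine (2.2 equiv) and NaHCO3 in MeCN iodinate C2 and then bring about iodocyclisation of the enol oxygen onto the alkyne (6-exo-dig, anti addition) to give the di-iodo enol ether F4. Bu3SnH with Pd(PPh3)4 in THF then replaces both vinylic iodine atoms by hydrogen and gives 15.

Step 25. The hydride may add 1,2 to a ketone, or the enolate may be protonated before it closes the rings. The fallback sets out from 30 and comes back at 31. Hydrogenation of the disubstituted enone double bond (H2, RhCl(PPh3)3, benzene) gives the saturated macrocyclic diketone F5. 1,8-Diazabicyclo[5.4.0]undec-7-ene in THF then equilibrates the C7 enolates, so that the transannular Michael addition of C8 to C16 runs under thermodynamic control and gives 31 after acidification.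

Further compounds
F1 | step 14 | (3S,4R)-4-formyl-3-[(2S)-2-methylbut-3-yn-1-yl]-2-oxotetrahydrofuran-3-yl acetate | CC(=O)O[C@]1(C[C@H](C)C#C)C(=O)OC[C@H]1C=O
F2 | step 14 | cis-fused bicyclic lactone: cyclohexane C10–C15 with exocyclic C12=CH2, C11–OSiEt3, C13 methyl and C15 acetoxy groups | CC(=O)O[C@@]12C[C@H](C)C(=C)[C@@H](O[Si](CC)(CC)CC)[C@@H]1COC2=O
F3 | step 14 | spiro-tetronic acid on the cyclohexane C10–C15 with exocyclic C12=CH2, C11–OSiEt3 and C10–CH2OH | O=C1C=C(O)[C@]2(O1)C[C@H](C)C(=C)[C@@H](O[Si](CC)(CC)CC)[C@@H]2CO
F4 | step 12 | C2-iodo analogue of 15 with an exocyclic iodomethylidene group on C12 (iodine anti to the ring oxygen) | O=C1C(I)=C2O/C(=C/I)[C@@H](C)C[C@]2(O1)[C@@H](CO)C(OC)OC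
F5 | step 25 | 8,9-dihydro derivative of 30 (saturated macrocyclic diketone) | C[C@@H]1C[C@H](C)C(=O)C2=C3O[C@@]4(C)[C@@H](C)C[C@]3(OC2=O)[C@@H](CCC1=O)[C@@H]4O
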